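Early on, the east run has made 28.4 % side product at 1.25 d with 59.1 % of its substrate left, and by 2.50 d that substrate reads 3.2 %.

| flask | substrate | reagent | remark | time |
|---|---|---|---|---|
| north-east | 0.30 M | 0.45 M | run made earlier |  |
| east | 0.15 M | 0.45 M | run made earlier |  |
| west | 0.22 M | 0.45 M | run made earlier |  |
| noon | 0.30 M | 0.450 M (fed, over 10 d) | all else is in the flask from the start; the feed brings no volume worth counting | 12 d |
| dawn | 0.30 M | 0.450 M | everything together at the start | 12 d |
| winter | 0.30 M (fed, over 10 d) | 0.450 M | all else is in the flask from the start; the feed brings no volume worth counting | 12 d |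

| run | time / d | side product / % | target / % | substrate / % |
|---|---|---|---|---|
| north-east | 1.04 | 64.8 | 11.7 | 18.4 |
| north-east | 2.00 | 80.2 | 11.3 | 0 |
| north-east | 5.00 | 80.3 | 2.8 | 1.8 |
| north-east | 12.0 | 80.7 | 0 | 0.1 |
| east | 1.25 | 28.4 | 8.8 | 59.1 |
| east | 2.50 | 70.8 | 13.3 | 3.2 |
| east | 6.00 | 74.7 | 1.3 | 1.2 |
| east | 15.0 | 74.6 | 0 | 0.8 |
| west | 1.67 | 74.2 | 12.4 | 5.5 |
| west | 5.00 | 79.3 | 3.1 | 1.3 |
| west | 10.0 | 78.7 | 0.4 | 0 |
| west | 15.0 | 79.7 | 0.6 | 0 |

(each reading ± 1 percentage point)

- a species is counted by the substrate in it: one side product counts as two

- the flask with the highest amount of side product, in percent of the substrate charged ("all alike" if they lie within 1.5 percentage points) (noon / dawn / winter / all alike)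
- final side product, as a percentage of the substrate charged, in noon
- final side product, as a percentage of the substrate charged, in dawn
- final side product, as a percentage of the substrate charged, in winter

Read as a logistic fall, with loss going as substrate times substrate consumed, those two readings give κ = 20.1 /M/d. In the north-east run, side product barely moves after 2.00 d, while target falls from 11.3 % to 2.8 % by 5.00 d, which I read as a first-order decay with k_d = 0.465 /d. So I let a target go two ways: onto substrate of concentration S, pseudo-first-order at k_s·S, or away at k_d. The east gain in side product gives k_s = 40.2 /M/d. The even-odds level S* = k_d/k_s = 0.0116 M is the substrate concentration at which a target is as likely to decay as to meet substrate. With f = S/(S + S*), side product takes 2f/(1 + f) of the substrate consumed.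

Dawn repeats north-east, so I put it at 80.7 %. For noon, the slow-feed end averages that share as S falls from the charge c to zero: 1 − (S*/2c)·ln(1 + 2c/S*) = 92.3 %, so I put noon between these two. For winter, I take S climbing from zero to a knee, then following S = 1/(κt). It crosses S* at t* = 4.29 d, earlier than the feed ends at 10 d. Each portion fed is then shared as 2f/(1 + f) = 2/(2 + t/t*), and the mean of this over the feed time t_f, 2(t*/t_f)·ln(1 + t_f/(2t*)) = 66.3 %, is my level for winter.

The forecast differs: all alike, with noon 80.5 % (75 % to 85 %), dawn 80.5 % (79 % to 82 %) and winter 78 % (62 % to 84 %), since “Feeding should therefore change little”.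

The flasks give noon as highest: noon 88.0 %, dawn 80.4 %, winter 63.8 %.

    substrate + reagent + by-product → target + 2 by-product (k = 2.30 /M²/h)
    substrate + reagent → target + by-product (k = 0.00150 /M/h)
    target → over-reaction product (k = 0.0260 /h)
    substrate + target → side product (k = 1.90 /M/h)

Winter's substrate stands at 0.0107 M after 6.00 d, close to S*, and at 0.00801 M after 10.0 d, below it. At 12.0 d winter is not quite at rest: it holds 2.57 % target with substrate at 0 %. At ten times that time, over-reaction product moves from 33.6 % to 36.2 %, while side product stays at 63.8 %. Noon stays at 88.0 %.

For the neighbour, noon with 0.18 M substrate, S* gives a slow-feed end of 88.8 %, and the east and west runs, with charges on either side of it, read 74.6 % and 79.7 %. The neighbour gives 82.1 %, below that end and above both runs.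

The numbers in the tables stem from a simulated flask on assumed constants; noise was put on by code.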